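The plan rests on disconnecting the C3–C4 bond of ring A. Ring B, with C5, the C8 methyl and the C7=C8 alkene, is taken from (R)-carvone, whose isopropenyl group is C4 carrying one of the geminal methyls. A single hydrogen-atom-transfer radical cyclization then closes ring A as a trans-decalin and completes the quaternary gem-dimethyl carbon C4. This is the feature the step exploits: the C4 radical is tertiary and sits on C5 of ring B. The cyclization substrate is carvone bearing on the future C10 a methyl group cis, and a 2-(phenylsulfonyl)allyl arm (C1–C3) trans, to the isopropenyl group.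

Key step: step 5

Remark: labdane numbering is used for the bicyclic compounds; the sulfonyl-bearing C2 (9, 12, 13) and the carbinol C9 of 12 are drawn as the expected epimers, and either epimer would serve because both centres are erased in steps 7 and 8.

Step 1
Reactants: 1 (R)-carvone
Product: 3 6-methylcarvone (both C6 epimers), via lithium dienolate of carvone 2 (not isolated)
Conditions: LiN(i-Pr)2 (1.05 equiv), THF, −78 °C; MeI, −78 → 0 °C
Reagents that add atoms: iodomethane, CI
Why: Kinetic α′-deprotonation gives the cross-conjugated dienolate, whose C-methylation (enolate alkylation) places the future C10 methyl; the configuration of this carbon is irrelevant because it is enolized again in step 4.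

Step 2
Reactants: 4 phenyl vinyl sulfone
Product: 5 2-(phenylsulfonyl)prop-2-en-1-ol
Conditions: 37% aq. CH2O, DABCO (0.5 equiv), THF/H2O, rt
Reagents that add atoms: formaldehyde, C=O
Why: Morita–Baylis–Hillman reaction, in which the amine adds to the vinyl sulfone, the α-sulfonyl carbanion is hydroxymethylated by formaldehyde and the amine is expelled again.

Step 3
Reactants: 5 2-(phenylsulfonyl)prop-2-en-1-ol
Product: 6 3-bromo-2-(phenylsulfonyl)prop-1-ene
Conditions: PBr3 (0.4 equiv), Et2O, 0 °C → rt
Reagents that add atoms: phosphorus tribromide, BrP(Br)Br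
Why: Standard conversion of a primary allylic alcohol into the bromide; SN2 and SN2′ displacement lead to the same product because the allyl unit carries no other substituent.

Step 4
Reactants: 3 6-methylcarvone (both C6 epimers); 6 3-bromo-2-(phenylsulfonyl)prop-1-ene
Product: 8 (5S,6S)-2,6-dimethyl-6-[2-(phenylsulfonyl)prop-2-en-1-yl]-5-(prop-1-en-2-yl)cyclohex-2-en-1-one, via lithium enolate of 6-methylcarvone 7 (not isolated)
Conditions: LiN(i-Pr)2 (1.1 equiv), THF, −78 → 0 °C; then 6 (1.2 equiv), −78 → −20 °C
Reagents that add atoms: none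
Why: Enolate C-alkylation by the 2-sulfonylallyl bromide (addition–elimination, SN2′ type) should occur on the face anti to the neighbouring isopropenyl group, which sets the quaternary C10 with methyl cis and the new arm trans to isopropenyl.

Step 5
Reactants: 8 (5S,6S)-2,6-dimethyl-6-[2-(phenylsulfonyl)prop-2-en-1-yl]-5-(prop-1-en-2-yl)cyclohex-2-en-1-one
Product: 9 (4aS,7S,8aS)-2,5,5,8a-tetramethyl-7-(phenylsulfonyl)-4a,5,6,7,8,8a-hexahydronaphthalen-1(4H)-one, in labdane numbering 4,4,8,10-tetramethyl-2α-(phenylsulfonyl)-trans-decal-7-en-9-one (5α-H, 10β-CH3)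
Conditions: Fe(acac)3 (0.3 equiv), PhSiH3 (2.5 equiv), EtOH/ethylene glycol (5:1), 0.02 M, 60 °C
Reagents that add atoms: none
Why: Trivalent iron is converted by PhSiH3 and ethanol into an iron hydride that transfers a hydrogen atom to the CH2 terminus of the isopropenyl group, the tertiary C4 radical adds to the unsubstituted terminus C3 of the vinyl sulfone, and the α-sulfonyl radical at C2 is reduced by divalent iron and protonated by ethanol, which returns trivalent iron. The closest known reaction type is the Fe(acac)3/PhSiH3 reductive olefin coupling (a hydrogen-atom-transfer-initiated Giese addition) run intramolecularly. Ring A should close in the 6-endo-trig mode, with both alkene carbons C2 and C3 inside the new ring, because the fully substituted C2 and the polarity match between the nucleophilic tertiary radical and the β-carbon of the vinyl sulfone disfavour 5-exo attack. The trans ring fusion is dictated by C5 and C10, whose two arms are trans on ring B and can bridge only to the trans-decalin; the single new centre C2 is set on protonation, with the sulfonyl group expected equatorial away from the axial C10 and C4 methyls, and is erased in step 8. The step needs chemoselective hydrogen-atom transfer to the isopropenyl alkene, which its electron-neutral 1,1-disubstituted character secures against the electron-poor enone and vinyl sulfone alkenes, and high dilution is chosen to favour ring closure over premature reduction of the radical.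

Step 6
Reactants: 9 4,4,8,10-tetramethyl-2α-(phenylsulfonyl)-trans-decal-7-en-9-one; 10 2-(2-bromoethyl)-1,3-dioxolane
Product: 12 9α-[2-(1,3-dioxolan-2-yl)ethyl]-9β-hydroxy-4,4,8,10-tetramethyl-2α-(phenylsulfonyl)-trans-decal-7-ene, via dioxolanylethylmagnesium bromide 11 (not isolated)
Conditions: 10, Mg, THF, 25 °C; 9 pre-stirred with anhydrous CeCl3 in THF, then 11, −78 → 0 °C; aq. NH4Cl
Reagents that add atoms: none
Why: CeCl3-promoted 1,2-addition of a primary Grignard reagent to the hindered enone carbonyl, the oxophilic cerium salt suppressing enolization; attack anti to the axial C10 methyl is expected, but the carbinol centre is removed in step 7.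

Step 7
Reactants: 12 9α-[2-(1,3-dioxolan-2-yl)ethyl]-9β-hydroxy-4,4,8,10-tetramethyl-2α-(phenylsulfonyl)-trans-decal-7-ene
Product: 13 9-[2-(1,3-dioxolan-2-yl)ethyl]-4,4,8,10-tetramethyl-2α-(phenylsulfonyl)-trans-decal-8-en-7-one
Conditions: [C5H5NH][CrO3Cl] (pyridinium chlorochromate, 3 equiv), Celite, CH2Cl2, rt
Reagents that add atoms: pyridinium chlorochromate, [O-][Cr](=O)(=O)Cl.c1cc[nH+]cc1
Why: Babler–Dauben oxidative transposition, in which the tertiary allylic chromate ester shifts to C7 by [3,3]-sigmatropic rearrangement and is oxidized by hexavalent chromium to the 8-en-7-one, the acetal and sulfone being inert.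

Step 8
Reactants: 13 9-[2-(1,3-dioxolan-2-yl)ethyl]-4,4,8,10-tetramethyl-2α-(phenylsulfonyl)-trans-decal-8-en-7-one
Product: 15 9β-[2-(1,3-dioxolan-2-yl)ethyl]-4,4,8,10-tetramethyl-trans-decal-7-en-7-yl trifluoromethanesulfonate (9α-H), via lithium C7 enolate 14 (not isolated)
Conditions: Li (excess), NH3(l)/THF, t-BuOH (1 equiv), −78 °C; isoprene; NH3 evaporated; PhNTf2 (2.5 equiv), THF, −78 °C → rt
Reagents that add atoms: N-phenylbis(trifluoromethanesulfonimide), O=S(=O)(N(c1ccccc1)S(=O)(=O)C(F)(F)F)C(F)(F)F
Why: Dissolving-metal (Birch-type) enone reduction should protonate C9 axially on the α-face, anti to the axial C10 methyl, so that the side chain becomes β-equatorial (9α-H) while the regiodefined C7 enolate persists, the same reagent cleaves the secondary C2–S bond (reductive desulfonylation), and O-triflation of the enolate fixes the C7=C8 position.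

Step 9
Reactants: 15 9β-[2-(1,3-dioxolan-2-yl)ethyl]-4,4,8,10-tetramethyl-trans-decal-7-en-7-yl trifluoromethanesulfonate
Product: 16 2-{2-[(1S,4aS,8aS)-2,5,5,8a-tetramethyl-1,4,4a,5,6,7,8,8a-octahydronaphthalen-1-yl]ethyl}-1,3-dioxolane (ethylene acetal of 14,15,16-trinorlabd-7-en-13-al)
Conditions: Pd(OAc)2 (5 mol%), PPh3 (10 mol%), HCO2H, n-Bu3N, DMF, 60 °C
Reagents that add atoms: none
Why: Palladium-catalysed formate reduction of an enol triflate, in which oxidative addition to zerovalent palladium, formate exchange, decarboxylation and reductive elimination replace the triflate by hydrogen without moving the alkene.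

Step 10
Reactants: 16 ethylene acetal of 14,15,16-trinorlabd-7-en-13-al
Product: 17 (5S,9S,10S)-14,15,16-trinorlabd-7-en-13-al
Conditions: 1 M aq. HCl, THF, rt
Reagents that add atoms: water, O
Why: Acid-catalysed acetal hydrolysis under conditions too mild to shift the trisubstituted C7=C8 alkene.

Step 11
Reactants: 17 (5S,9S,10S)-14,15,16-trinorlabd-7-en-13-al
Product: 18 (5S,9S,10S)-15,16-dinorlabd-7-en-13-yne
Conditions: dimethyl (1-diazo-2-oxopropyl)phosphonate, K2CO3, MeOH, 0 °C → rt
Reagents that add atoms: dimethyl (1-diazo-2-oxopropyl)phosphonate, CC(=O)C(=[N+]=[N-])P(=O)(OC)OC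
Why: Ohira–Bestmann (Seyferth–Gilbert) homologation, in which the diazomethylphosphonate anion formed in situ adds to the aldehyde and the alkylidene carbene left after loss of phosphate and N2 rearranges to the terminal alkyne, under conditions mild enough for an enolizable aldehyde.

Step 12
Reactants: 18 (5S,9S,10S)-15,16-dinorlabd-7-en-13-yne
Product: 20 (5S,9S,10S)-labda-7,13E-dien-15-ol, via alkenyl(dimethyl)alane 19 (not isolated)
Conditions: AlMe3 (3 equiv), Cp2ZrCl2 (0.25 equiv), CH2Cl2, 0 °C → rt; then (CH2O)n, THF, 0 °C → rt; aq. potassium sodium tartrate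
Reagents that add atoms: trimethylaluminium, C[Al](C)C; paraformaldehyde (as formaldehyde), C=O
Why: Negishi zirconium-catalysed methylalumination adds methyl and aluminium syn across the terminal alkyne with methyl at the internal carbon C13, and the alkenylalane is hydroxymethylated by formaldehyde with retention, so the 13E geometry follows from the syn addition.

Step 13
Reactants: 20 (5S,9S,10S)-labda-7,13E-dien-15-ol
Product: 21 (5S,9S,10S)-labda-7,13E-dien-15-yl hydrogen malonate (CNP0279336.1)
Conditions: Meldrum's acid (1.1 equiv), toluene, 90 °C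
Reagents that add atoms: Meldrum's acid (2,2-dimethyl-1,3-dioxane-4,6-dione), CC1(C)OC(=O)CC(=O)O1
Why: Thermal acylation of the primary allylic alcohol by Meldrum's acid opens the dioxanedione with loss of acetone and should give the malonic acid half ester directly, without protecting groups.

Compound list
1 | (R)-carvone, (5R)-2-methyl-5-(prop-1-en-2-yl)cyclohex-2-en-1-one | CC1=CC[C@@H](C(C)=C)CC1=O | starting material
2 | kinetic (cross-conjugated) lithium dienolate of (R)-carvone | CC1=CC[C@@H](C(C)=C)C=C1O[Li] | intermediate (not isolated)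
3 | (5R,6RS)-2,6-dimethyl-5-(prop-1-en-2-yl)cyclohex-2-en-1-one (6-methylcarvone, both C6 epimers) | CC1=CC[C@@H](C(C)=C)C(C)C1=O | intermediate
4 | phenyl vinyl sulfone | C=CS(=O)(=O)c1ccccc1 | starting material
5 | 2-(phenylsulfonyl)prop-2-en-1-ol | C=C(CO)S(=O)(=O)c1ccccc1 | intermediate
6 | 3-bromo-2-(phenylsulfonyl)prop-1-ene | C=C(CBr)S(=O)(=O)c1ccccc1 | intermediate
7 | lithium enolate of 6-methylcarvone (tetrasubstituted enolate, ring enone alkene retained) | CC1=CC[C@@H](C(C)=C)C(C)=C1O[Li] | intermediate (not isolated)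
8 | (5S,6S)-2,6-dimethyl-6-[2-(phenylsulfonyl)prop-2-en-1-yl]-5-(prop-1-en-2-yl)cyclohex-2-en-1-one (methyl cis, sulfonylallyl arm trans to isopropenyl) | CC1=CC[C@@H](C(C)=C)[C@](C)(CC(=C)S(=O)(=O)c2ccccc2)C1=O | intermediate
9 | (4aS,7S,8aS)-2,5,5,8a-tetramethyl-7-(phenylsulfonyl)-4a,5,6,7,8,8a-hexahydronaphthalen-1(4H)-one; 4,4,8,10-tetramethyl-2α-(phenylsulfonyl)-trans-decal-7-en-9-one | CC1=CC[C@H]2C(C)(C)C[C@H](S(=O)(=O)c3ccccc3)C[C@]2(C)C1=O | intermediate
10 | 2-(2-bromoethyl)-1,3-dioxolane | BrCCC1OCCO1 | starting material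
11 | [2-(1,3-dioxolan-2-yl)ethyl]magnesium bromide | Br[Mg]CCC1OCCO1 | intermediate (not isolated)
12 | 9α-[2-(1,3-dioxolan-2-yl)ethyl]-9β-hydroxy-4,4,8,10-tetramethyl-2α-(phenylsulfonyl)-trans-decal-7-ene (5α-H, 10β-CH3) | CC1=CC[C@H]2C(C)(C)C[C@H](S(=O)(=O)c3ccccc3)C[C@]2(C)[C@]1(O)CCC4OCCO4 | intermediate
13 | 9-[2-(1,3-dioxolan-2-yl)ethyl]-4,4,8,10-tetramethyl-2α-(phenylsulfonyl)-trans-decal-8-en-7-one (5α-H, 10β-CH3) | O=C1C[C@H]2C(C)(C)C[C@H](S(=O)(=O)c3ccccc3)C[C@]2(C)C(CCC4OCCO4)=C1C | intermediate
14 | lithium 9β-[2-(1,3-dioxolan-2-yl)ethyl]-4,4,8,10-tetramethyl-trans-decal-7-en-7-olate (9α-H, sulfone removed) | CC1=C(O[Li])C[C@H]2C(C)(C)CCC[C@]2(C)[C@H]1CCC3OCCO3 | intermediate (not isolated)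
15 | 9β-[2-(1,3-dioxolan-2-yl)ethyl]-4,4,8,10-tetramethyl-trans-decal-7-en-7-yl trifluoromethanesulfonate (9α-H) | CC1=C(OS(=O)(=O)C(F)(F)F)C[C@H]2C(C)(C)CCC[C@]2(C)[C@H]1CCC3OCCO3 | intermediate
16 | 2-{2-[(1S,4aS,8aS)-2,5,5,8a-tetramethyl-1,4,4a,5,6,7,8,8a-octahydronaphthalen-1-yl]ethyl}-1,3-dioxolane | CC1=CC[C@H]2C(C)(C)CCC[C@]2(C)[C@H]1CCC3OCCO3 | intermediate
17 | (5S,9S,10S)-14,15,16-trinorlabd-7-en-13-al | CC1=CC[C@H]2C(C)(C)CCC[C@]2(C)[C@H]1CCC=O | intermediate
18 | (5S,9S,10S)-15,16-dinorlabd-7-en-13-yne | CC1=CC[C@H]2C(C)(C)CCC[C@]2(C)[C@H]1CCC#C | intermediate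
19 | (13E)-14-(dimethylalumanyl)-15-norlabda-7,13-diene | CC1=CC[C@H]2C(C)(C)CCC[C@]2(C)[C@H]1CC/C(C)=C/[Al](C)C | intermediate (not isolated)
20 | (5S,9S,10S)-labda-7,13E-dien-15-ol | CC1=CC[C@H]2C(C)(C)CCC[C@]2(C)[C@H]1CC/C(C)=C/CO | intermediate
21 | (5S,9S,10S)-labda-7,13E-dien-15-yl hydrogen malonate; 3-oxo-3-{[(2E)-3-methyl-5-[(1S,4aS,8aS)-2,5,5,8a-tetramethyl-1,4,4a,5,6,7,8,8a-octahydronaphthalen-1-yl]pent-2-en-1-yl]oxy}propanoic acid | CC1=CC[C@H]2C(C)(C)CCC[C@]2(C)[C@H]1CC/C(C)=C/COC(=O)CC(=O)O | target

Total step count: 13.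
Longest linear sequence: 12 steps (4 → 5 → 6 → 8 → 9 → 12 → 13 → 15 → 16 → 17 → 18 → 20 → 21); 11 steps from (R)-carvone.

Steps most likely to fail

Step 5. The C4 radical may be reduced before it cyclizes (net hydrogenation of the isopropenyl group), or hydrogen-atom transfer may stray to the enone or vinyl sulfone alkenes, because hydride donor and radical are generated together and their concentrations cannot be set independently. The fallback sets out from 8: Markovnikov addition of HBr (HBr/AcOH, 0 °C) to the isopropenyl group should give the 2-bromopropan-2-yl analogue of 8 F1. Slow addition of Bu3SnH with AIBN in benzene at 80 °C would then generate the same tertiary C4 radical by bromine abstraction at a stannane concentration that can be kept low. Closure in the 6-endo mode onto the vinyl sulfone and hydrogen transfer from the stannane bring the sequence back to the route at 9.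

Step 8. Several events share one flask. The enolate may be protonated early and over-reduced, the C2–S bond may be cleaved incompletely, or the lithium amide formed alongside may consume PhNTf2 and leave O-triflation incomplete. The fallback sets out from 13: the same Li/NH3 reduction is quenched with ClP(O)(OEt)2 instead, which should give the C7 enol diethyl phosphate analogue of 15 F2, a robust compound that can be purified. Reduction with Li in EtNH2/t-BuOH/THF at 0 °C should cleave the vinylic C–O bond with retention of the alkene position and strip any surviving sulfone. This comes back to the route at 16 and bypasses 15 and step 9.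

Step 6. Deprotonation (γ-enolization at C6 or removal of the proton α to the sulfone) or plain lack of reactivity at the neopentyl-type carbonyl may outrun 1,2-addition of the functionalized primary Grignard reagent. The fallback sets out from 9 and uses allylmagnesium bromide, which adds to hindered ketones through a cyclic six-membered transition state. It should give the 9-allyl tertiary allylic alcohol F3. Oxidative transposition with [C5H5NH][CrO3Cl] as in step 7 would give the 9-allyl-8-en-7-one F4. Li/NH3 reduction with PhNTf2 trapping as in step 8 would give the 9β-allyl enol triflate F5, and palladium–formate reduction as in step 9 the 9β-allyl 7-ene F6. Hydroboration of the terminal alkene with 9-BBN (the trisubstituted ring alkene reacting far more slowly) and NaOH/H2O2 oxidation would give the primary alcohol 14,15,16-trinorlabd-7-en-13-ol F7. Dess–Martin oxidation then comes back to the route at 17.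

Further compounds
F1 | step 5 | (5R,6S)-5-(2-bromopropan-2-yl)-2,6-dimethyl-6-[2-(phenylsulfonyl)prop-2-en-1-yl]cyclohex-2-en-1-one | CC1=CC[C@@H](C(C)(C)Br)[C@](C)(CC(=C)S(=O)(=O)c2ccccc2)C1=O
F2 | step 8 | 9β-[2-(1,3-dioxolan-2-yl)ethyl]-4,4,8,10-tetramethyl-trans-decal-7-en-7-yl diethyl phosphate (9α-H) | CC1=C(OP(=O)(OCC)OCC)C[C@H]2C(C)(C)CCC[C@]2(C)[C@H]1CCC3OCCO3
F3 | step 6 | 9α-allyl-9β-hydroxy-4,4,8,10-tetramethyl-2α-(phenylsulfonyl)-trans-decal-7-ene | CC1=CC[C@H]2C(C)(C)C[C@H](S(=O)(=O)c3ccccc3)C[C@]2(C)[C@]1(O)CC=C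
F4 | step 6 | 9-allyl-4,4,8,10-tetramethyl-2α-(phenylsulfonyl)-trans-decal-8-en-7-one | O=C1C[C@H]2C(C)(C)C[C@H](S(=O)(=O)c3ccccc3)C[C@]2(C)C(CC=C)=C1C
F5 | step 6 | 9β-allyl-4,4,8,10-tetramethyl-trans-decal-7-en-7-yl trifluoromethanesulfonate (9α-H) | CC1=C(OS(=O)(=O)C(F)(F)F)C[C@H]2C(C)(C)CCC[C@]2(C)[C@H]1CC=C
F6 | step 6 | 9β-allyl-4,4,8,10-tetramethyl-trans-decal-7-ene (9α-H) | CC1=CC[C@H]2C(C)(C)CCC[C@]2(C)[C@H]1CC=C
F7 | step 6 | (5S,9S,10S)-14,15,16-trinorlabd-7-en-13-ol | CC1=CC[C@H]2C(C)(C)CCC[C@]2(C)[C@H]1CCCO
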